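The earlier runs and the new flask were generated by integration for an exercise, and the scatter is random.

If I want the longer chains from this charge, do I stop the flask at 30 h (amber) or leave it until 60 h (violet)?

| setting | oak | cedar | amber | violet |
|---|---|---|---|---|
| Z | 0.052 M | 0.081 M | 0.037 M | 0.037 M |
| L | 0.5 mol% | 0.5 mol% | 0.5 mol% | 0.5 mol% |
| remark | run made earlier | run made earlier |  |  |
| time |  |  | 30 h | 60 h |

| oak: time / h | oak: Q / % | cedar: time / h | cedar: Q / % |
|---|---|---|---|
| 1.33 | 0.5 | 1.33 | 0 |
| 2.50 | 0.2 | 2.50 | 0.4 |
| 5.00 | 1.9 | 5.00 | 1.7 |
| 10.0 | 4.2 | 10.0 | 9.5 |
| 20.0 | 22.5 | 20.0 | 37.0 |

(readings scatter by 1 percentage point)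

- which of the two ends with the longer chains by the average number of monomer units in a chain (chains begun, living or dead) ("neither" if they lie within 10 %) (amber / violet / neither)
- average number of monomer units in a chain (chains begun, living or dead) at the end, amber
- average number of monomer units in a chain (chains begun, living or dead) at the end, violet

- the average divides the monomer in chains by the number of chains begun, living and dead together
- what was read earlier has a scatter of 1 percentage point, one standard deviation
- the earlier runs do not show the number of chains; that part of a forecast is a guess

I reckon with the charge length 200, the ratio [Z]/[L] as charged, which is the target degree of polymerisation. If each L begins no more than one chain, the length in a flask is the charge length times the conversion, divided by the share of L that has begun a chain.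

Oak and cedar roughly superimpose on [Z] times time, so I read conversion on that scale. Amber's product of 66.6 M·min lies just beyond oak's 62.4 M·min at its last reading, so I take amber's conversion as at least the 22.5 % read there. Violet's 133 M·min lies beyond cedar's 97.2 M·min, so I take violet's as at least the 37.0 % read there.

With the share at one, these readings give floors of 45.0 for amber and 74.0 for violet, and a smaller share lifts both. The share is a guess, since the runs do not show chains. Violet's lead goes only if the share grows between the two times by as much as the conversion does, and the floors do not give that conversion ratio. Violet's floor stands above amber's, so I leave the flask until 60 h and expect violet to be longer.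

The forecast also says violet, with 52 for amber and 115 for violet: “If every L starts one chain, the full-conversion length is 200 units, giving about 50 and 115”.

Violet ends longer, at 236 against 150 for amber, with Q at 76.4 % in violet and 30.8 % in amber.

    Z + X → E + Q (k = 2.96 L mol⁻¹ h⁻¹)
    L → X (k = 0.0286 h⁻¹)
    Z + E → Q + E, rate k3*[E]*[Z] (k = 352 L mol⁻¹ h⁻¹)

Through the charge length, these figures give a share of about 41.0 % of L begun in amber and about 64.9 % in violet. A neighbour of violet, charged with 0.015 M of Z at the same loading and run for the same time, has the same charge length. Its Q of 35.5 % and its length of 124 give a share of about 57.1 %.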